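**Plan**
- Retrosynthesis: after masking the two catechol O–H as silyl ethers, the side chain is cut twice in one operation, at the S–O(alkyl) bond and at the CH2–CH2 bond, back to a benzylic zinc chloride, formaldehyde and SO3·pyridine. The benzylic C–Zn/C–Cl carbon goes back to a formyl group and the C2–Br bond back to 5-bromovanillin.
- Forward: the benzene ring is bought. Bromine enters C2 (para to OMe), OMe becomes OH, both phenols become OTBS, and CHO is taken to CH2OH and CH2Cl. The two-carbon chain and its sulfate are then assembled in one flask from three components, and fluoride plus cation exchange finish the route.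
- Enabling feature: the benzylic CH2 on ring carbon C1 can hold a carbon–zinc bond that the C2/C3 aryl bromides tolerate. The chain oxygen is born as a zinc alkoxide exactly where the sulfate ester sits, so the same oxygen captures SO3.
- Helpers: the TBS ethers on O4/O5, the benzylic chloride/zinc and the ammonium counter-ion. The chloride and zinc leave in the key step, the others in the last step.
- Stereochemistry: the target has no stereocentre and none arises on the way.

Key step: step 6

Assumption: the target is achiral, so "single enantiomer" is taken to mean the one compound drawn; the hydrogen sulfate is delivered as the free acid.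

**Step 1**
Reactants: 1 5-bromovanillin (3-bromo-4-hydroxy-5-methoxybenzaldehyde)
Product: 2 2,3-dibromo-4-hydroxy-5-methoxybenzaldehyde
Conditions: Br2 (1.2 equiv), Fe powder (cat.), NaOAc, AcOH, rt
Reagents that add atoms: bromine, BrBr
Why: Electrophilic aromatic bromination: of the two free ring positions the one para to the methoxy group is the more activated, so the second bromine should enter beside the first and give the 2,3-dibromo pattern.

**Step 2**
Reactants: 2 2,3-dibromo-4-hydroxy-5-methoxybenzaldehyde
Product: 3 2,3-dibromo-4,5-dihydroxybenzaldehyde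
Conditions: BBr3 (3 equiv), CH2Cl2, −78 °C → rt; then H2O
Reagents that add atoms: none
Why: Lewis-acid cleavage of the aryl methyl ether with BBr3 (bromide attacks the methyl group of the boron-bound ether); the aldehyde is only complexed and the aryl bromides are inert, so hydrolysis should return the free catechol aldehyde.

**Step 3**
Reactants: 3 2,3-dibromo-4,5-dihydroxybenzaldehyde
Product: 4 2,3-dibromo-4,5-bis(tert-butyldimethylsilyloxy)benzaldehyde
Conditions: TBSCl (2.6 equiv), imidazole (5 equiv), DMF, rt
Reagents that add atoms: tert-butyldimethylsilyl chloride, CC(C)(C)[Si](C)(C)Cl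
Why: O-Silylation of both phenols with TBSCl/imidazole should give ethers that tolerate hydride, phosphonium and organozinc chemistry and can later be cut by fluoride without harm to a sulfate ester.

**Step 4**
Reactants: 4 2,3-dibromo-4,5-bis(tert-butyldimethylsilyloxy)benzaldehyde
Product: 5 [2,3-dibromo-4,5-bis(tert-butyldimethylsilyloxy)phenyl]methanol
Conditions: DIBAL-H (1.2 equiv), CH2Cl2, −78 °C; aq. Rochelle salt
Reagents that add atoms: none
Why: 1,2-Hydride reduction of the aldehyde with DIBAL-H in an aprotic medium at low temperature, which avoids alkoxide-induced loss of the silyl group para to the formyl group and leaves the aryl bromides alone.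

**Step 5**
Reactants: 5 [2,3-dibromo-4,5-bis(tert-butyldimethylsilyloxy)phenyl]methanol
Product: 6 2,3-dibromo-4,5-bis(tert-butyldimethylsilyloxy)benzyl chloride
Conditions: PPh3 (1.3 equiv), NCS (1.3 equiv), CH2Cl2, 0 °C → rt
Reagents that add atoms: N-chlorosuccinimide, O=C1CCC(=O)N1Cl
Why: Appel-type deoxychlorination: the alkoxyphosphonium ion formed from PPh3/NCS is displaced by chloride under neutral conditions, so the aryl silyl ethers should survive.

**Step 6**
Reactants: 6 2,3-dibromo-4,5-bis(tert-butyldimethylsilyloxy)benzyl chloride; 7 formaldehyde (monomer in THF, freshly cracked from paraformaldehyde); 8 sulfur trioxide–pyridine complex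
Product: 11 ammonium 2-[2,3-dibromo-4,5-bis(tert-butyldimethylsilyloxy)phenyl]ethyl sulfate, via benzylzinc chloride 9 (not isolated), via chlorozinc alkoxide 10 (not isolated)
Conditions: Zn dust (1.5 equiv, activated with BrCH2CH2Br/TMSCl), LiCl (1.5 equiv), THF, 25 °C; filter from Zn; 7 (1.2 equiv), THF, −78 → 0 °C; 8 (1.5 equiv), THF/DMF, 0 °C → rt; aq. NH4Cl/NH3 work-up
Reagents that add atoms: ammonium chloride, [NH4+].[Cl-]
Why: Proposed new method: zinc inserts into the benzylic C–Cl bond of 6 (LiCl-assisted, 25 °C), the C–Zn bond of 9 adds to the C=O of monomeric formaldehyde 7 and forms the benzylic CH2–CH2O bond, and the oxygen of the chlorozinc alkoxide 10 then attacks the sulfur of 8 and expels pyridine, so that the carbon chain and the sulfate ester arise in one flask. The closest known reaction types are the LiCl-mediated preparation of benzylic zinc chlorides with their 1,2-addition to aldehydes and the O-sulfation of alcohols and alkoxides with SO3–amine complexes; only the capture of the zinc alkoxide by the SO3 complex in the same pot is new. No ring is closed and no stereocentre is formed. The step needs insertion at the sp3 C–Cl bond and not at the two aryl C–Br bonds, which the weaker benzylic bond and the electron-rich bis(silyloxy) ring should secure at 25 °C. It also needs attack through the benzylic carbon and not through an ortho ring carbon, which the bromine on C2 and the bulky silyloxy group beside C6 favour. Formaldehyde is kept in slight excess so that no benzylzinc is left to be C-sulfonated, and the two silyl ethers keep the catechol oxygens away from SO3.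

**Step 7**
Reactants: 11 ammonium 2-[2,3-dibromo-4,5-bis(tert-butyldimethylsilyloxy)phenyl]ethyl sulfate
Product: 12 2-(2,3-dibromo-4,5-dihydroxyphenyl)ethyl hydrogen sulfate
Conditions: NH4F (6 equiv), MeOH, rt, argon; evaporate; then Dowex 50W-X8 (H+ form), H2O, 0 °C; freeze-dry
Reagents that add atoms: none
Why: Fluoride should cleave the two aryl silyl ethers (strong Si–F bond, phenoxide leaving group) under nearly neutral conditions to which the alkyl sulfate monoester anion and the aryl bromides are inert, and strong-acid cation exchange then replaces ammonium by H+ to give the free hydrogen sulfate.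

**Compound list**
1 | 5-bromovanillin (3-bromo-4-hydroxy-5-methoxybenzaldehyde) | COc1cc(C=O)cc(Br)c1O | starting material
2 | 2,3-dibromo-4-hydroxy-5-methoxybenzaldehyde | COc1cc(C=O)c(Br)c(Br)c1O | intermediate
3 | 2,3-dibromo-4,5-dihydroxybenzaldehyde | O=Cc1cc(O)c(O)c(Br)c1Br | intermediate
4 | 2,3-dibromo-4,5-bis(tert-butyldimethylsilyloxy)benzaldehyde | O=Cc1cc(O[Si](C)(C)C(C)(C)C)c(O[Si](C)(C)C(C)(C)C)c(Br)c1Br | intermediate
5 | [2,3-dibromo-4,5-bis(tert-butyldimethylsilyloxy)phenyl]methanol | OCc1cc(O[Si](C)(C)C(C)(C)C)c(O[Si](C)(C)C(C)(C)C)c(Br)c1Br | intermediate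
6 | 2,3-dibromo-4,5-bis(tert-butyldimethylsilyloxy)benzyl chloride | ClCc1cc(O[Si](C)(C)C(C)(C)C)c(O[Si](C)(C)C(C)(C)C)c(Br)c1Br | intermediate
7 | formaldehyde (monomer, from paraformaldehyde) | C=O | starting material
8 | sulfur trioxide–pyridine complex | O=S(=O)([O-])[n+]1ccccc1 | starting material
9 | [2,3-dibromo-4,5-bis(tert-butyldimethylsilyloxy)benzyl]zinc chloride (LiCl complex in THF) | Cl[Zn]Cc1cc(O[Si](C)(C)C(C)(C)C)c(O[Si](C)(C)C(C)(C)C)c(Br)c1Br | intermediate (not isolated)
10 | chlorozinc 2-[2,3-dibromo-4,5-bis(tert-butyldimethylsilyloxy)phenyl]ethoxide | Cl[Zn]OCCc1cc(O[Si](C)(C)C(C)(C)C)c(O[Si](C)(C)C(C)(C)C)c(Br)c1Br | intermediate (not isolated)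
11 | ammonium 2-[2,3-dibromo-4,5-bis(tert-butyldimethylsilyloxy)phenyl]ethyl sulfate | [NH4+].[O-]S(=O)(=O)OCCc1cc(O[Si](C)(C)C(C)(C)C)c(O[Si](C)(C)C(C)(C)C)c(Br)c1Br | intermediate
12 | 2-(2,3-dibromo-4,5-dihydroxyphenyl)ethyl hydrogen sulfate | O=S(=O)(O)OCCc1cc(O)c(O)c(Br)c1Br | target

**Totals**
Total step count: 7. Longest linear sequence: 7 steps (1 → 12).

**Steps most likely to fail**

1. Step 6 (proposed new method). Several processes may go wrong:
   - zinc insertion spreading to the aryl C–Br bonds, or Wurtz coupling of the benzylic zinc;
   - attack of formaldehyde through the ortho ring carbon;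
   - further addition of formaldehyde to the zinc alkoxide before O-sulfation;
   - sluggish O-sulfation of an aggregated zinc alkoxide.

   The fallback uses known chemistry only, sets out from 4 and comes back at 11. Wittig methylenation (Ph3P+CH3 Br−, KOtBu, THF, 0 °C) should give 2,3-dibromo-4,5-bis(tert-butyldimethylsilyloxy)styrene F1, which already holds the same CH–CH2 bond. Anti-Markovnikov hydroboration with 9-BBN (THF, 0 °C → rt) gives B-[2-(2,3-dibromo-4,5-bis(tert-butyldimethylsilyloxy)phenyl)ethyl]-9-borabicyclo[3.3.1]nonane F2, which is not isolated but oxidised with NaBO3·4H2O (THF/H2O, rt) to 2-[2,3-dibromo-4,5-bis(tert-butyldimethylsilyloxy)phenyl]ethanol F3. O-Sulfation with 8 (pyridine, rt) and work-up with aqueous NH3 then give 11.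

2. Step 7. The freed catechol may be oxidised by air in the ammonia-containing medium, and the sulfate ester may be lost by acid-catalysed solvolysis when the free hydrogen sulfate is concentrated. The fallback moves the desilylation before the sulfation; it sets out from 6 and comes back at 12. The zinc alkoxide 10 is made as in step 6 but quenched with aqueous NH4Cl instead of being treated with 8, which gives the alcohol F3 described above. KHF2 in MeOH (rt) removes both silyl groups to give 2-(2,3-dibromo-4,5-dihydroxyphenyl)ethanol F4. H2SO4/DCC in DMF at 0 °C, a reagent pair that sulfates aliphatic hydroxyl groups in preference to phenols, should then give 12 directly as the hydrogen sulfate, which is purified by reversed-phase chromatography and freeze-dried.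

3. Step 3. The silyl group on O4 sits between a bromine and the neighbouring silyloxy group and para to the formyl group, so hydrolytic loss of it during work-up, chromatography or the following reduction is the likely failure. The fallback removes the formyl group before silylation; it sets out from 3 and comes back at 5. NaBH4 (THF/H2O, 0 °C) reduces the unprotected aldehyde to 2,3-dibromo-4,5-dihydroxybenzyl alcohol F5. Excess TBSCl/imidazole (DMF, rt) silylates all three hydroxyl groups to tert-butyl{[2,3-dibromo-4,5-bis(tert-butyldimethylsilyloxy)phenyl]methoxy}dimethylsilane F6. AcOH/THF/H2O (rt) then removes the alkyl silyl ether selectively, since aryl silyl ethers are the more acid-resistant, and gives 5.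

**Further compounds**
F1 | step 6 | 2,3-dibromo-4,5-bis(tert-butyldimethylsilyloxy)styrene | C=Cc1cc(O[Si](C)(C)C(C)(C)C)c(O[Si](C)(C)C(C)(C)C)c(Br)c1Br
F2 | step 6 | B-[2-(2,3-dibromo-4,5-bis(tert-butyldimethylsilyloxy)phenyl)ethyl]-9-borabicyclo[3.3.1]nonane | C1CC2CCCC(C1)B2CCc1cc(O[Si](C)(C)C(C)(C)C)c(O[Si](C)(C)C(C)(C)C)c(Br)c1Br
F3 | step 6 | 2-[2,3-dibromo-4,5-bis(tert-butyldimethylsilyloxy)phenyl]ethanol | OCCc1cc(O[Si](C)(C)C(C)(C)C)c(O[Si](C)(C)C(C)(C)C)c(Br)c1Br
F4 | step 7 | 2-(2,3-dibromo-4,5-dihydroxyphenyl)ethanol | OCCc1cc(O)c(O)c(Br)c1Br
F5 | step 3 | 2,3-dibromo-4,5-dihydroxybenzyl alcohol | OCc1cc(O)c(O)c(Br)c1Br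
F6 | step 3 | tert-butyl{[2,3-dibromo-4,5-bis(tert-butyldimethylsilyloxy)phenyl]methoxy}dimethylsilane | CC(C)(C)[Si](C)(C)OCc1cc(O[Si](C)(C)C(C)(C)C)c(O[Si](C)(C)C(C)(C)C)c(Br)c1Br
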